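The readings were generated by integration with made-up constants, noise included.

**Late stall.** Late in the theta run homo product gains 2.2 percentage points between 30.0 min and 40.0 min, although open intermediate holds 20.4% at the start of that stretch, and I want to know what that stall is worth for ochre and teal.

common to all: starting material 20 mM
- theta: fresh partner 18 mM; coupling partner 84 mM; run made earlier
- alpha: fresh partner 18 mM; coupling partner 130 mM; run made earlier
- beta: fresh partner 27 mM; coupling partner 60 mM; run made earlier
- ochre: fresh partner 18.0 mM; coupling partner 60.0 mM; time 50 min
- teal: fresh partner 18.0 mM; coupling partner 60.0 mM; time 80 min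

| run | time / min | over-reaction product / % | starting material / % | target / % | open intermediate / % | homo product / % |
|---|---|---|---|---|---|---|
| theta | 4.00 | 0 | 7.0 | 4.1 | 76.4 | 13.3 |
| theta | 10.0 | 0.1 | 0.7 | 8.1 | 55.1 | 33.5 |
| theta | 20.0 | 1.0 | 0 | 20.1 | 30.5 | 50.4 |
| theta | 30.0 | 2.0 | 0 | 24.7 | 20.4 | 53.7 |
| theta | 40.0 | 4.2 | 0.7 | 25.1 | 12.0 | 55.9 |
| alpha | 3.00 | 0.3 | 3.3 | 1.3 | 83.2 | 11.9 |
| alpha | 6.00 | 0 | 1.4 | 8.7 | 65.5 | 25.1 |
| alpha | 12.0 | 1.0 | 0.2 | 16.0 | 42.6 | 41.5 |
| alpha | 20.0 | 0.1 | 0.5 | 23.1 | 28.7 | 47.2 |
| alpha | 40.0 | 4.7 | 0.8 | 29.4 | 11.1 | 52.4 |
| beta | 3.00 | 0 | 26.9 | 0 | 68.0 | 6.8 |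
| beta | 6.00 | 0 | 8.4 | 4.2 | 69.7 | 18.7 |
| beta | 12.0 | 1.8 | 0.7 | 11.8 | 51.2 | 34.8 |
| beta | 20.0 | 1.9 | 0 | 21.5 | 32.0 | 45.2 |
| beta | 40.0 | 7.1 | 0 | 30.5 | 11.3 | 53.4 |

(each reading ± 1 percentage point)

- percentages count the starting material that a species holds: one homo product counts as two
- a reading or a percentage of target counts all its forms, free or not

- which of these there is most of at the end, counted by the starting material in it, ochre (over-reaction product / homo product / open intermediate / target)
- which of these there is most of at the end, counted by the starting material in it, teal (over-reaction product / homo product / open intermediate / target)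
- the largest of these amounts at the end, in percent of the starting material charged, ochre
- the largest of these amounts at the end, in percent of the starting material charged, teal

**Homo constant.** One homo product takes two open intermediate, so I try the square of c(open intermediate): I divide the gain of homo product per minute by the squared mean c(open intermediate), both as fractions of the charge. Between 4.00 min and 10.0 min in the theta run this reads 0.0779 min⁻¹, my homo constant, and between 30.0 min and 40.0 min it reads 0.0838 min⁻¹, so I keep the square of a second-order step, and both figures are readings with the scatter of the runs.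

**Opposite outcome.** For target to end above homo product, open intermediate at the last reading would have to exceed the gap between them. In the theta run that gap is 31 points against 12.0%, and in the beta run 23 points against 11.3%. Ochre and teal share their fresh partner with theta and their coupling partner with beta, so I name homo product for both. Holding the rate of theta's last reading, I add 1.1 points for ochre and 4.5 points for teal to the homo product of that reading, which gives 57.0% and 60.4%, a rough estimate taken from a run with more coupling partner.

**The forecast.** The forecast names homo product for ochre and homo product for teal, at 59% and 61%, finding that “Homo forms early and then nearly stalls”; its ochre figure stands above mine.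

**The flask.** Ochre gives homo product at 59.5% and teal homo product at 60.7%, with 10.6% still open intermediate in ochre, on this scheme:

    starting material + coupling partner → open intermediate (k = 0.163 M⁻¹ s⁻¹)
    coupling partner + fresh partner → second intermediate (k = 0.0289 M⁻¹ s⁻¹)
    open intermediate + second intermediate → target (k = 0.0396 M⁻¹ s⁻¹)
    2 open intermediate → homo product (k = 0.0340 M⁻¹ s⁻¹)
    target → over-reaction product (k = 2.10 × 10⁻⁴ s⁻¹)
    coupling partner + target ⇌ idle adduct, settled at all times (K = 19.0 M⁻¹)

**Constant reused.** In ochre from 25.0 min to 50.0 min, open intermediate falls from 27.3% to 10.6%, the homo constant gives 7 points, and homo product gains 6.5 points. In teal from 40.0 min to 80.0 min, open intermediate falls from 14.9% to 4.24%, the constant gives 2.9 points, and homo product gains 2.5 points.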